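The runs stem from a simulated flask for an exercise.

By 12.0 h the flask had nearly stopped climbing: I read 26.3% of left-handed product there and 26.6% at 20.0 h, a step of 0.3 percentage points against a scatter of 0.3 points.

the same everywhere: left-handed substrate 0.066 M; right-handed substrate 0.066 M; partner 0.0792 M; free catalyst 9.9 mM
- zeta: the very flask that is asked about, followed so far
- flask: time 20 h

zeta run (percent of the left-handed substrate and right-handed substrate together charged)

| time / h | left-handed product / % |
|---|---|
| 3.00 | 20.1 |
| 6.00 | 24.2 |
| 10.0 | 26.1 |
| 12.0 | 26.3 |
| 15.0 | 26.5 |
| 20.0 | 26.6 |

(readings scatter by 0.3 percentage points)

- free catalyst is single-handed; left-handed substrate and right-handed substrate are mirror images of each other, charged as a racemate, each of them at the stated concentration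
- removed left-handed product is counted in
- on the list of suspects stand: partner + free catalyst + left-handed substrate -> free catalyst + left-handed product; partner + free catalyst + right-handed substrate -> free catalyst + right-handed product; free catalyst -> spent catalyst
- additions bring no volume worth counting

- south: at 20 h add partner, 100% of the amount charged, then wait 20 h
- north-west: change nothing and wait 20 h more
- east: at 20 h add free catalyst, 100% of the amount charged, then wait 20 h
- south-east: at 20 h take out 90% of the left-handed product then present, then wait 20 h

* left-handed product, in percent of the left-handed substrate and right-handed substrate together first charged, at 20 h
* what to do for the largest gain in left-handed product; "none" if nothing gains more than 2 percentage points (south / north-west / east / south-east / none)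
* left-handed product present, with what was taken out counted in, in percent of the left-handed substrate and right-handed substrate together first charged, after north-west
* left-handed product present, with what was taken out counted in, in percent of the left-handed substrate and right-handed substrate together first charged, after east

On the suspects' list, left-handed substrate disappears in proportion to itself, so I carried L, the natural logarithm of its charge over what remains. At the last reading L = 0.759, taking that one product reading as the measure of substrate used. L equals the step's rate constant, times the mean partner the working catalyst met, times free catalyst summed over time. This replaces the partner curve by one mean, an error I meant to check later.

Two ways reached that plateau. In the first, partner ends at zero. Its charge equals 60.0% of the substrates together, so the right-handed product would stand at 33.4%, which asks for a selectivity factor of 1.45 in favour of right-handed substrate. In the second, free catalyst dies. The gap to the plateau shrank between 3.00 h and 6.00 h at 0.332 h⁻¹, and the summed catalyst is then its charge over that constant. Each way took the plateau reading as its input and spent one free number on it, so neither way tested that reading or the other way. The ways part at the options, with south resting on the first and east on the second, and I could not choose between them from this run.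

The forecast gave 26.6% now, 26.7% after north-west and 26.8% after east, and chose south: “So I expect partner to restart the reaction, extra catalyst to do little, and product removal to do nothing.”

The flask gave 26.7%, 26.8% after north-west and 31.9% after east. The best option was east, gaining 5.2 points against 0.36 points for south.

    partner + free catalyst + left-handed substrate → free catalyst + left-handed product (k = 460 L² mol⁻² h⁻¹)
    partner + free catalyst + right-handed substrate → free catalyst + right-handed product (k = 260 L² mol⁻² h⁻¹)
    free catalyst → spent catalyst (k = 0.240 h⁻¹)

Free catalyst fell with a half-life of 2.9 h to 0.823% at 20.0 h, and both product steps ran while it lasted, half their turnover done by 1.25 h and 1.43 h. Partner still stood at 26.2% of its charge at 20.0 h. Dividing L by the first rate constant and by the summed catalyst, charge over decay constant, gave a mean partner of 0.0400 M, lower than the charge of 0.0792 M and higher than the 0.0207 M at the end. In the neighbour flask charged with 0.20 M of partner, L was 2.33, giving a mean partner of 0.123 M, lower than that charge and higher than its final 0.0921 M.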